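Late in the beta run, at 15.0 min, right-handed substrate and left-handed substrate both read 41.5% of the pair charged, although the catalyst is single-handed and left-handed product stands at 9.8%.

all flasks: left-handed substrate 1.1 M; right-handed substrate 1.1 M

| flask | partner | protic impurity | free catalyst | remark | time |
|---|---|---|---|---|---|
| delta | 0.66 M | 0.022 M | 3.1 mM | run made earlier |  |
| beta | 0.66 M | 0.022 M | 4.8 mM | run made earlier |  |
| flask | 0.660 M | 0.0220 M | 2.2 mM |  | 25 min |

| run | time / min | right-handed substrate / % | left-handed substrate / % | left-handed product / % |
|---|---|---|---|---|
| delta | 1.33 | 50.3 | 48.0 | 1.8 |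
| delta | 2.50 | 47.7 | 48.1 | 1.0 |
| delta | 4.00 | 49.7 | 48.7 | 3.0 |
| delta | 8.00 | 46.3 | 45.7 | 3.7 |
| delta | 15.0 | 44.7 | 43.2 | 8.7 |
| beta | 3.00 | 48.1 | 45.8 | 3.5 |
| beta | 6.00 | 44.8 | 44.4 | 5.6 |
| beta | 10.0 | 42.7 | 42.3 | 7.3 |
| beta | 12.0 | 42.2 | 43.4 | 9.1 |
| beta | 15.0 | 41.5 | 41.5 | 9.8 |

(each reading ± 1 percentage point)

- free catalyst is single-handed; left-handed substrate and right-handed substrate are mirror images of each other, charged as a racemate, each of them at the stated concentration
- the numbers in the tables scatter with a standard deviation of 1 percentage point

- whether the excess of right-handed substrate over left-handed substrate among what is left of the two reaches 80% by 25 min (yes / no)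
- the highest excess of right-handed substrate over left-handed substrate among what is left of the two up to 25 min

These readings don't clash: right-handed substrate is being lost too, to something the tables don't follow, so left-handed product alone doesn't measure an excess. It does give you a test, though. For this kinetic resolution to reach 80% with right-handed substrate held at its charge, left-handed substrate must give up 44.4% of the whole charge.

Now scale the last delta reading of left-handed product in proportion to catalyst and time, which gives 10.3% for this flask. Call this the reach, the left-handed product expected from a flask by linear scaling of delta. The reach is less than the need, so my answer is no. With right-handed substrate untouched, that reach gives an excess of 11.5%, a rough estimate resting on one scattered reading and on a proportion that need not hold.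

The forecast also says no, with a top of 0.5%, lower than my rough estimate, on the grounds of “so little conversion and selectivity this low”.

The flask gives no, with a top of 0.388%.

    free catalyst + left-handed substrate ⇌ catalyst intermediate A (K = 0.550 M⁻¹, k = 670 M⁻¹ min⁻¹)
    2 free catalyst ⇌ resting dimer (K = 68000 M⁻¹, k = 51.0 M⁻¹ min⁻¹)
    partner + protic impurity → quenched reagent (k = 1.50 M⁻¹ min⁻¹)
    partner + catalyst intermediate B → free catalyst + right-handed product (k = 19.0 M⁻¹ min⁻¹)
    left-handed substrate ⇌ right-handed substrate (k = 0.170 min⁻¹)
    partner + catalyst intermediate A → free catalyst + left-handed product (k = 45.0 M⁻¹ min⁻¹)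
    free catalyst + right-handed substrate ⇌ catalyst intermediate B (K = 0.910 M⁻¹, k = 1300 M⁻¹ min⁻¹)

At 25.0 min this flask holds left-handed product 8.28% and right-handed product 5.89%, against a reach of 10.3%. The neighbour charged with 5.5 × 10⁻⁴ M of free catalyst has a reach of 2.57%; its top is 0.121%, well under the forecast's figure, and it gives left-handed product 3.31%.

The earlier runs and the new flask stem from a simulated flask with constants of no real substance, noise included.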